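Euchrenone b1 is genistein carrying three prenyl groups. Every aryl–CH2 bond lies ortho to a phenolic oxygen: C6 of ring A next to O5, C8 of ring A next to O7, C3' of ring B next to O4'. All three bonds are disconnected back to O-bound 2-methylbut-3-en-2-yl groups. Heating this tris(tertiary allyl) ether of genistein should move each five-carbon unit from oxygen to carbon by a [3,3] shift, invert it into a normal prenyl group and release the three phenols. One isomerisation therefore ends at the target. The crowded O5 ether is made on the open-chain deoxybenzoin, before ring C and its C4=O···H–O5 chelate exist.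

Key step: step 4

Assumption: 2-(4-hydroxyphenyl)-1-(2,4,6-trihydroxyphenyl)ethan-1-one, the bulk intermediate of genistein manufacture, is taken as purchasable. If it is not, it is one BF3·OEt2-mediated acylation of phloroglucinol with 4-hydroxyphenylacetic acid away.

Remark: the target, 5,7,4'-trihydroxy-6,8,3'-tris(3-methylbut-2-enyl)isoflavone (C30H34O5), is achiral and has no stereogenic alkene, so no stereochemistry has to be set.

Step 1
Reactants: 1 2-methylbut-3-yn-2-ol; 2 2-(4-hydroxyphenyl)-1-(2,4,6-trihydroxyphenyl)ethan-1-one
Product: 4 1-[2-hydroxy-4,6-bis(2-methylbut-3-yn-2-yloxy)phenyl]-2-[4-(2-methylbut-3-yn-2-yloxy)phenyl]ethan-1-one, via 2-methylbut-3-yn-2-yl trifluoroacetate 3 (not isolated)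
Conditions: 1 (3.8 equiv), (CF3CO)2O, DBU, MeCN, −5 °C; then transferred into 2, DBU, CuCl2·2H2O (1 mol %), MeCN–DMF, −5 to 0 °C
Reagents that add atoms: trifluoroacetic anhydride, O=C(OC(=O)C(F)(F)F)C(F)(F)F (its CF3CO group is present in 3 only and leaves again on the way to 4)
Why: Copper-catalysed propargylic substitution (O-propargylation of phenols): the tertiary ester ionises by way of its copper acetylide to an allenylidene-type electrophile that phenoxides trap at the tertiary carbon at 0 °C, and because the ketone of a 2,6-dihydroxyaryl ketone can chelate only one ortho OH at a time, O4, O4' and one ortho oxygen are etherified while the last OH, now firmly chelated and shielded, is left for the ring closure.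

Step 2
Reactants: 4 1-[2-hydroxy-4,6-bis(2-methylbut-3-yn-2-yloxy)phenyl]-2-[4-(2-methylbut-3-yn-2-yloxy)phenyl]ethan-1-one
Product: 6 5,7,4'-tris-O-(2-methylbut-3-yn-2-yl)genistein, via enaminone 5 (not isolated)
Conditions: Me2NCH(OMe)2 (4 equiv), toluene, 70 °C
Reagents that add atoms: N,N-dimethylformamide dimethyl acetal, COC(OC)N(C)C (supplies C2–H of ring C)
Why: Deoxybenzoin route to isoflavones: the amide acetal condenses with the doubly activated CH2 to enaminone 5, whose β-carbon is attacked by the free ortho phenol (oxa-Michael addition, then loss of Me2NH) to close ring C under neutral to mildly basic conditions, at a temperature well below the onset of the propargyl Claisen cyclisation to chromenes.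

Step 3
Reactants: 6 5,7,4'-tris-O-(2-methylbut-3-yn-2-yl)genistein
Product: 7 5,7,4'-tris-O-(2-methylbut-3-en-2-yl)genistein
Conditions: H2 (1 atm), Pd/CaCO3 poisoned with Pb(OAc)2, quinoline, EtOAc, 20 °C, stopped at 3 equiv H2; concentrated below 30 °C and used at once
Reagents that add atoms: none
Why: Lindlar semi-hydrogenation: the terminal alkynes displace the product vinyl groups and the vinylogous-ester C2=C3 bond from the lead- and quinoline-poisoned palladium surface, so hydrogen uptake can be cut off at three equivalents; the ethers are kept at or below room temperature to postpone any [3,3] shift.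

Step 4
Reactants: 7 5,7,4'-tris-O-(2-methylbut-3-en-2-yl)genistein
Product: 10 euchrenone b1 (5,7,4'-trihydroxy-6,8,3'-triprenylisoflavone), via 6-prenyl bis-ether 8 (not isolated), via 6,8-diprenyl mono-ether 9 (not isolated)
Conditions: PhNEt2 (degassed, 0.05 M), Ar, dark, 90 °C, then 130 °C
Reagents that add atoms: none
Why: Each Ar–O–CMe2–CH=CH2 unit passes through a concerted chair-like [3,3] transition state in which the vinyl CH2 bonds to the ortho ring carbon as the O–CMe2 bond breaks, and the resulting cyclohexadienone tautomerises to the phenol, so allyl inversion turns the tertiary ether into the normal 3-methylbut-2-enyl group. The reaction type is the aromatic Claisen rearrangement of aryl 1,1-dimethylallyl ethers, which the gem-dimethyl group makes unusually easy and which tolerates being run several-fold on one polyphenol ether. No ring is closed and no stereocentre or stereogenic alkene is created. The step needs site selectivity: the O4' unit can reach only C3' or its symmetry equivalent C5', and the O5 unit only C6, because its other ortho position is the ring-fusion carbon C4a. For the O7 unit the choice of C8 over C6 is secured twice, since the O5 ether, compressed against C4=O, should move first during the 90 °C hold and fill C6 (a later attack there gives a dienone that cannot aromatise and reverts), and as long as O5 is still alkylated C6 is walled in by two tertiary alkoxy groups while C8 has only the ring oxygen O1 as second neighbour. The amine solvent buffers the acidic 7-OH as it is released, so that neither heterolysis of the remaining tertiary ethers nor ring closure of the ortho-prenylphenols is acid-catalysed.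

Compound list
1 | 2-methylbut-3-yn-2-ol | CC(C)(O)C#C | starting material
2 | 2-(4-hydroxyphenyl)-1-(2,4,6-trihydroxyphenyl)ethan-1-one | O=C(Cc1ccc(O)cc1)c1c(O)cc(O)cc1O | starting material
3 | 2-methylbut-3-yn-2-yl trifluoroacetate (not isolated) | C#CC(C)(C)OC(=O)C(F)(F)F | intermediate
4 | 1-[2-hydroxy-4,6-bis(2-methylbut-3-yn-2-yloxy)phenyl]-2-[4-(2-methylbut-3-yn-2-yloxy)phenyl]ethan-1-one | C#CC(C)(C)Oc1ccc(CC(=O)c2c(O)cc(OC(C)(C)C#C)cc2OC(C)(C)C#C)cc1 | intermediate
5 | (E)-3-(dimethylamino)-1-[2-hydroxy-4,6-bis(2-methylbut-3-yn-2-yloxy)phenyl]-2-[4-(2-methylbut-3-yn-2-yloxy)phenyl]prop-2-en-1-one (not isolated; drawn E, the push–pull alkene isomerises freely and its geometry is lost on ring closure) | CN(C)/C=C(/C(=O)c1c(O)cc(OC(C)(C)C#C)cc1OC(C)(C)C#C)c1ccc(OC(C)(C)C#C)cc1 | intermediate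
6 | 5,7,4'-tris-O-(2-methylbut-3-yn-2-yl)genistein | C#CC(C)(C)Oc1ccc(-c2coc3cc(OC(C)(C)C#C)cc(OC(C)(C)C#C)c3c2=O)cc1 | intermediate
7 | 5,7,4'-tris-O-(2-methylbut-3-en-2-yl)genistein (precursor of the key step) | C=CC(C)(C)Oc1ccc(-c2coc3cc(OC(C)(C)C=C)cc(OC(C)(C)C=C)c3c2=O)cc1 | intermediate
8 | 6-prenyl-7,4'-bis-O-(2-methylbut-3-en-2-yl)genistein, 5-OH free (not isolated) | C=CC(C)(C)Oc1ccc(-c2coc3cc(OC(C)(C)C=C)c(CC=C(C)C)c(O)c3c2=O)cc1 | intermediate
9 | 6,8-diprenyl-4'-O-(2-methylbut-3-en-2-yl)genistein (not isolated) | C=CC(C)(C)Oc1ccc(-c2coc3c(CC=C(C)C)c(O)c(CC=C(C)C)c(O)c3c2=O)cc1 | intermediate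
10 | euchrenone b1 | CC(C)=CCc1cc(-c2coc3c(CC=C(C)C)c(O)c(CC=C(C)C)c(O)c3c2=O)ccc1O | target

Total step count: 4
Longest linear sequence: 4 steps (2 → 4 → 6 → 7 → 10)

Steps most likely to fail

Step 4. Three things may go wrong.
- The O7 unit may be delivered to C6 before the O5 unit has moved. The O5 unit can then only travel on by a Claisen–Cope relay and would arrive at C8 in the reversed orientation.
- The tertiary C–O bonds may break heterolytically with loss of isoprene.
- The freed phenols may add to their prenyl neighbours.

The fallback sets out from 7 and returns at 10, and the shifts are no longer run together. Eu(fod)3 (fod = 6,6,7,7,8,8,8-heptafluoro-2,2-dimethyloctane-3,5-dionate, 10 mol %) in CHCl3 at 45–50 °C binds in the C4=O/O5 pocket. It should trigger only the O5-to-C6 shift, and 8 is now isolated. With C6 filled, 8 is heated at 130 °C in PhNEt2 containing acetic anhydride, then treated with DMAP at room temperature. Each phenol is thus capped as soon as it appears, giving euchrenone b1 triacetate F1. Methanolysis with K2CO3 in MeOH at 0 °C then gives 10.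

Step 1. The etherification may stall after two oxygens because the third is flanked by the acyl group. The phloroglucinol ring or the benzylic CH2 may be alkylated at carbon. The trifluoroacetate may be lost by elimination during the slow third etherification.

The fallback sets out from 2 and returns at 6, bypassing 4 and step 2, because ring C is closed first. A Vilsmeier-type one-carbon insertion (BF3·OEt2, DMF, MeSO2Cl, 60 °C) converts 2 into genistein F2, in which the CH2 is gone. Trifluoroacetate 3 under the same CuCl2·2H2O/DBU conditions etherifies the two unchelated oxygens to give 7,4'-bis-O-(2-methylbut-3-yn-2-yl)genistein F3. The chelated O5–H is then treated alone with a large excess of fresh 3, DBU and CuCl2·2H2O at 0 °C to room temperature. Unreacted F3 is recovered and recycled until 6 is reached.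

Step 3. One of the three vinyl groups may be over-reduced, or hydrogen uptake may stay incomplete. Either outcome leaves mixtures that differ by two hydrogens and resist separation.

The fallback sets out from 6 and returns at 7, and it replaces hydrogenation by hydrosilylation followed by protodesilylation. [Cp*Ru(MeCN)3]PF6 (5 mol %) and (EtO)3SiH in CH2Cl2 at 0 °C add Si–H once to each alkyne to give 5,7,4'-tris-O-[2-methyl-3-(triethoxysilyl)but-3-en-2-yl]genistein F4. The regiochemistry of addition is immaterial, since either vinylsilane gives the same vinyl group. AgF in THF–MeOH–H2O at room temperature in the dark then exchanges silicon for hydrogen. This sequence cannot reduce an alkene further.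

Further compounds
F1 | step 4 | euchrenone b1 triacetate | CC(=O)Oc1ccc(-c2coc3c(CC=C(C)C)c(OC(C)=O)c(CC=C(C)C)c(OC(C)=O)c3c2=O)cc1CC=C(C)C
F2 | step 1 | genistein | O=c1c(-c2ccc(O)cc2)coc2cc(O)cc(O)c12
F3 | step 1 | 7,4'-bis-O-(2-methylbut-3-yn-2-yl)genistein | C#CC(C)(C)Oc1ccc(-c2coc3cc(OC(C)(C)C#C)cc(O)c3c2=O)cc1
F4 | step 3 | 5,7,4'-tris-O-[2-methyl-3-(triethoxysilyl)but-3-en-2-yl]genistein | C=C([Si](OCC)(OCC)OCC)C(C)(C)Oc1ccc(-c2coc3cc(OC(C)(C)C(=C)[Si](OCC)(OCC)OCC)cc(OC(C)(C)C(=C)[Si](OCC)(OCC)OCC)c3c2=O)cc1
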